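**Retrosynthetic overview**

- Target ⇒ (last step) a monocyclic potassium cyclopentyltrifluoroborate that already carries the ester, the C4 carbinol and a C8 methyl ketone, plus diphenyl(vinyl)sulfonium triflate. One operation forms C1–C10 (Giese addition of the tertiary C1 radical), C8–C9 (ylide addition to the ketone) and C9–O (oxirane).
- Enabling feature: the C8–C9 oxirane is fused to the seven-membered ring one methylene (C10) away from the quaternary ring-fusion carbon C1. The C9–C10 ethano bridge therefore joins a carbon that can be a methyl ketone (C8) to a carbon that can be a tertiary radical (C1).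
- Trifluoroborate ⇐ pinacol boronate: ester on O6, isopropyl on C4 by organocerium addition to a C4 ketone, C5–C6 and C1–B by one-pot asymmetric conjugate boration–aldol of 3-methylcyclopent-2-en-1-one with ketal-protected 3-oxobutanal.
- The boron on C1 is a temporary stereocentre and the radical precursor: it relays chirality to C5, C6 and C4, then leaves in the last step, which sets C1 anew.
- Ring order: cyclopentane (from the enone), then cycloheptane and oxirane together in the last step.

Key step: step 7

Numbering: carbons are numbered as in the daucane skeleton of the target and kept for all intermediates: C1 quaternary ring-fusion carbon (methyl), C2, C3, C4 (carbinol, isopropyl), C5 (ring-fusion CH), C6 (ester carbon), C7, C8 (oxirane carbon with methyl), C9 (oxirane CH), C10.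

Assumption: (R,R)-QuinoxP* is taken to give the enolate antipode that leads to 5S after aldol trapping anti to boron; if the sense of induction or of the relay is the opposite, the mirror-image ligand is used, since C1 is erased in step 7.

**Step 1**
Reactants: 1 ethyl 2-(2-methyl-1,3-dioxolan-2-yl)acetate
Product: 2 2-(2-methyl-1,3-dioxolan-2-yl)acetaldehyde
Conditions: iBu2AlH (1.05 equiv), CH2Cl2, −78 °C; then KNaC4H4O6 (aq)
Reagents that add atoms: none
Why: Half-reduction of an ester with iBu2AlH at −78 °C should stop at the aldehyde oxidation level and forms no stereocentre.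

**Step 2**
Reactants: 3 3-methylcyclopent-2-en-1-one; 2 2-(2-methyl-1,3-dioxolan-2-yl)acetaldehyde
Product: 6 (2S,3R)-2-[(1S)-1-hydroxy-2-(2-methyl-1,3-dioxolan-2-yl)ethyl]-3-methyl-3-(4,4,5,5-tetramethyl-1,3,2-dioxaborolan-2-yl)cyclopentan-1-one, via boron enolate 4 (not isolated), via boron aldolate 5 (not isolated)
Conditions: B2pin2 (1.1 equiv), Cu(MeCN)4PF6 (5 mol%), (R,R)-QuinoxP* (6 mol%), LiOtBu (10 mol%), THF, rt; then 2, −40 to 0 °C; pH 7 buffer
Reagents that add atoms: bis(pinacolato)diboron, CC1(C)OB(OC1(C)C)B1OC(C)(C)C(C)(C)O1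
Why: Copper-catalysed asymmetric conjugate boration of a β-substituted cyclic enone gives a regiodefined pinacolboron enolate that is trapped in an aldol addition, in which the ligand sets C1, the aldehyde adds to C5 on the face opposite the boryl group, and the closed chair (Zimmerman–Traxler) transition state of the E-enolate gives the anti aldol, the required 5S,6S pair.

**Step 3**
Reactants: 6 the aldol adduct of step 2
Product: 7 (1R,2S,3R)-2-[(1S)-1-hydroxy-2-(2-methyl-1,3-dioxolan-2-yl)ethyl]-3-methyl-1-(propan-2-yl)-3-(4,4,5,5-tetramethyl-1,3,2-dioxaborolan-2-yl)cyclopentan-1-ol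
Conditions: iPrMgCl (4 equiv), CeCl3 (4 equiv), THF, −78 °C; then NH4Cl (aq)
Reagents that add atoms: isopropylmagnesium chloride, CC(C)[Mg]Cl
Why: Organocerium 1,2-addition, which suppresses enolisation, β-hydride reduction and attack at boron, should occur on the ketone face opposite the C5 side chain, so that the new hydroxyl is cis to C6 and the isopropyl group trans (4R).

**Step 4**
Reactants: 7 the diol of step 3; 8 4-methoxybenzoyl chloride
Product: 9 (1S)-1-[(1S,2R,5R)-2-hydroxy-5-methyl-2-(propan-2-yl)-5-(4,4,5,5-tetramethyl-1,3,2-dioxaborolan-2-yl)cyclopentyl]-2-(2-methyl-1,3-dioxolan-2-yl)ethyl 4-methoxybenzoate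
Conditions: DMAP (0.2 equiv), Et3N, CH2Cl2, 0 °C to rt
Reagents that add atoms: none
Why: DMAP-catalysed acyl transfer should be selective for the secondary C6 hydroxyl over the hindered tertiary C4 hydroxyl and touches no stereocentre.

**Step 5**
Reactants: 9 the ketal ester of step 4
Product: 10 (1S)-1-[(1S,2R,5R)-2-hydroxy-5-methyl-2-(propan-2-yl)-5-(4,4,5,5-tetramethyl-1,3,2-dioxaborolan-2-yl)cyclopentyl]-3-oxobutyl 4-methoxybenzoate
Conditions: PPTS (0.2 equiv), acetone/H2O (10:1), 50 °C
Reagents that add atoms: water, O
Why: Mild acid-catalysed hydrolysis of the dioxolane should unmask the C8 methyl ketone while the ester, the tertiary alcohol and the pinacol boronate stay intact.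

**Step 6**
Reactants: 10 the keto boronate of step 5
Product: 11 potassium trifluoro{(1R,2S,3R)-3-hydroxy-2-[(1S)-1-(4-methoxybenzoyloxy)-3-oxobutyl]-1-methyl-3-(propan-2-yl)cyclopentyl}borate
Conditions: KHF2 (4.5 equiv, aq), MeOH, rt
Reagents that add atoms: potassium hydrogen difluoride, [K+].[F-].F
Why: Fluoride exchange of a pinacol boronate with KHF2 should give the trifluoroborate needed for single-electron oxidation, and the configuration at C1 no longer matters because it is erased in step 7.

**Step 7**
Reactants: 11 the trifluoroborate of step 6; 12 diphenyl(vinyl)sulfonium trifluoromethanesulfonate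
Product: 17 (1R,4R,5S,6S,8R,9S)-8,9-epoxy-4-hydroxydaucan-6-yl 4-methoxybenzoate (oxirane oxygen anti to the C1 methyl), via C1 radical 13 (not isolated), via sulfonio radical 14 (not isolated), via sulfonium ylide 15 (not isolated), via betaine 16 (not isolated)
Conditions: 12 (1.5 equiv), 9-mesityl-10-methylacridinium tetrafluoroborate (5 mol%), KF (2 equiv), degassed MeCN, 450 nm LEDs, 25 °C
Reagents that add atoms: none
Why: Proposed new method: the excited acridinium oxidises the trifluoroborate to the tertiary radical 13, which adds to the CH2 terminus of 12 (C1–C10); the sulfonio radical 14 is reduced by the acridine radical to ylide 15 (radical–polar crossover), whose carbon C9 adds to the C8 ketone to give betaine 16 (C8–C9), and the C8 alkoxide then displaces diphenyl sulfide from C9. The closest known reaction types are the photoredox Giese addition of tertiary alkyltrifluoroborates followed by radical–polar crossover and polar ring closure, and the base-mediated epoxy-annulation of vinylsulfonium salts with tethered ketones, which closes five- to seven-membered rings. The cycloheptane closes by 7-exo-trig attack of the ylide carbon on the carbonyl and the oxirane by 3-exo-tet displacement of diphenyl sulfide (intramolecular Corey–Chaykovsky epoxidation). C1 is set by addition of the acceptor to the planar radical anti to the C5 side chain, which gives the trans ring fusion. C8 and C9 are set in the ylide addition: only the betaine with O− and S+ anti can close, which makes the oxirane cis-fused, and the α face is expected because the diphenylsulfonio group takes the pseudo-equatorial site anti to the C10–C1 bond while the C8 methyl lies pseudo-axial on the β face and the C6 ester stays equatorial. The step needs radical capture by 12 to outrun reversible 5-exo attack of the C1 radical on the C8 carbonyl, and needs the ylide to choose the ketone over the ester and over proton transfer; the very electrophilic acceptor in excess, the low basicity of the sulfonium ylide and the higher electrophilicity of the ketone should secure this.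

**Compound list**

1 | ethyl 2-(2-methyl-1,3-dioxolan-2-yl)acetate | CCOC(=O)CC1(C)OCCO1 | starting material
2 | 2-(2-methyl-1,3-dioxolan-2-yl)acetaldehyde | O=CCC1(C)OCCO1 | intermediate
3 | 3-methylcyclopent-2-en-1-one | CC1=CC(=O)CC1 | starting material
4 | pinacolboron enolate of (3R)-3-methyl-3-(pinacolatoboryl)cyclopentanone, enolised towards C5 | C[C@]1(B2OC(C)(C)C(C)(C)O2)CCC(OB3OC(C)(C)C(C)(C)O3)=C1 | intermediate
5 | O6-pinacolboryl aldolate of 6 | CC1(C[C@H](OB2OC(C)(C)C(C)(C)O2)[C@H]3C(=O)CC[C@]3(C)B4OC(C)(C)C(C)(C)O4)OCCO1 | intermediate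
6 | (2S,3R)-2-[(1S)-1-hydroxy-2-(2-methyl-1,3-dioxolan-2-yl)ethyl]-3-methyl-3-(4,4,5,5-tetramethyl-1,3,2-dioxaborolan-2-yl)cyclopentan-1-one | CC1(C[C@H](O)[C@H]2C(=O)CC[C@]2(C)B3OC(C)(C)C(C)(C)O3)OCCO1 | intermediate
7 | (1R,2S,3R)-2-[(1S)-1-hydroxy-2-(2-methyl-1,3-dioxolan-2-yl)ethyl]-3-methyl-1-(propan-2-yl)-3-(4,4,5,5-tetramethyl-1,3,2-dioxaborolan-2-yl)cyclopentan-1-ol | CC1(C[C@H](O)[C@H]2[C@](O)(C(C)C)CC[C@]2(C)B3OC(C)(C)C(C)(C)O3)OCCO1 | intermediate
8 | 4-methoxybenzoyl chloride | COc1ccc(C(Cl)=O)cc1 | starting material
9 | (1S)-1-[(1S,2R,5R)-2-hydroxy-5-methyl-2-(propan-2-yl)-5-(4,4,5,5-tetramethyl-1,3,2-dioxaborolan-2-yl)cyclopentyl]-2-(2-methyl-1,3-dioxolan-2-yl)ethyl 4-methoxybenzoate | COc1ccc(C(=O)O[C@@H](CC2(C)OCCO2)[C@H]3[C@](O)(C(C)C)CC[C@]3(C)B4OC(C)(C)C(C)(C)O4)cc1 | intermediate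
10 | (1S)-1-[(1S,2R,5R)-2-hydroxy-5-methyl-2-(propan-2-yl)-5-(4,4,5,5-tetramethyl-1,3,2-dioxaborolan-2-yl)cyclopentyl]-3-oxobutyl 4-methoxybenzoate | COc1ccc(C(=O)O[C@@H](CC(C)=O)[C@H]2[C@](O)(C(C)C)CC[C@]2(C)B3OC(C)(C)C(C)(C)O3)cc1 | intermediate
11 | potassium trifluoro{(1R,2S,3R)-3-hydroxy-2-[(1S)-1-(4-methoxybenzoyloxy)-3-oxobutyl]-1-methyl-3-(propan-2-yl)cyclopentyl}borate | COc1ccc(C(=O)O[C@@H](CC(C)=O)[C@H]2[C@](O)(C(C)C)CC[C@]2(C)[B-](F)(F)F)cc1.[K+] | intermediate
12 | diphenyl(vinyl)sulfonium trifluoromethanesulfonate | C=C[S+](c1ccccc1)c1ccccc1.[O-]S(=O)(=O)C(F)(F)F | starting material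
13 | tertiary C1 radical formed from 11 by loss of the BF3 unit | COc1ccc(C(=O)O[C@@H](CC(C)=O)[C@H]2[C@](O)(C(C)C)CC[C]2C)cc1 | intermediate
14 | C9 (α-sulfonio) radical: adduct of 13 and the cation of 12, shown as its triflate | COc1ccc(C(=O)O[C@@H](CC(C)=O)[C@H]2[C@](O)(C(C)C)CC[C@]2(C)C[CH][S+](c3ccccc3)c3ccccc3)cc1.[O-]S(=O)(=O)C(F)(F)F | intermediate
15 | diphenylsulfonium ylide at C9 (C1–C10 formed; C10 trans to C6 on the cyclopentane) | COc1ccc(C(=O)O[C@@H](CC(C)=O)[C@H]2[C@](O)(C(C)C)CC[C@]2(C)C[CH-][S+](c3ccccc3)c3ccccc3)cc1 | intermediate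
16 | betaine: C8 alkoxide (α) and C9 diphenylsulfonio group (β) on the closed trans-fused seven-membered ring | COc1ccc(C(=O)O[C@H]2C[C@]([O-])(C)[C@H]([S+](c3ccccc3)c3ccccc3)C[C@@]3(C)CC[C@@](O)(C(C)C)[C@H]23)cc1 | intermediate
17 | (1R,4R,5S,6S,8R,9S)-8,9-epoxy-4-hydroxydaucan-6-yl 4-methoxybenzoate | COc1ccc(C(=O)O[C@H]2C[C@@]3(C)O[C@H]3C[C@@]3(C)CC[C@@](O)(C(C)C)[C@H]23)cc1 | target

Total step count: 7. Longest linear sequence: 7 steps (1 → 17).

**Steps most likely to fail**

1. Step 7 (Proposed new method). What may go wrong: the ylide adds to the wrong face of the ketone and gives the β-oxirane; the tertiary radical is captured too slowly by the acceptor; or the sulfonium intermediate loses diphenyl sulfide by elimination before the ring closes. The fallback uses known reactions and forms the two bonds in separate steps. It sets out from 11: photoredox radical allylation with allyl phenyl sulfone (same acridinium photocatalyst, KF, MeCN, blue LEDs) should give the C1-allyl ketone F1, with the allyl group anti to the C5 side chain. Methylenation of the C8 ketone under non-basic Lombardo–Takai conditions (Zn, CH2Br2, TiCl4, THF) gives the diene F2. Ring-closing metathesis with the second-generation Grubbs catalyst RuCl2(H2IMes)(PCy3)(=CHPh) in CH2Cl2 at 40 °C closes the cycloheptene ester F3 with the C8=C9 double bond. Epoxidation with mCPBA/NaHCO3 in CH2Cl2, expected on the α face anti to the C1 methyl, comes back to the route at 17.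

2. Step 3. What may go wrong: enolisation or β-hydride reduction of the hindered ketone instead of addition, retro-aldol cleavage of the β-hydroxy ketone, or attack of the reagent at boron. The fallback sets out from 6: addition of 2-propenylmagnesium bromide/CeCl3 (THF, −78 °C), an sp2 nucleophile that cannot transfer a β-hydride and is less hindered, should give the isopropenyl carbinol F4. Hydrogenation of its only C=C bond (H2, Pd/C, EtOAc) comes back to the route at 7.

3. Step 2. What may go wrong: erosion of diastereoselectivity when the boron enolate is trapped in the same pot, and retro-aldol loss during work-up.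

**Further compounds**

F1 | step 7 | (1S)-1-[(1S,2R,5R)-2-hydroxy-5-methyl-2-(propan-2-yl)-5-(prop-2-en-1-yl)cyclopentyl]-3-oxobutyl 4-methoxybenzoate | COc1ccc(C(=O)O[C@@H](CC(C)=O)[C@H]2[C@](O)(C(C)C)CC[C@]2(C)CC=C)cc1
F2 | step 7 | (1S)-1-[(1S,2R,5R)-2-hydroxy-5-methyl-2-(propan-2-yl)-5-(prop-2-en-1-yl)cyclopentyl]-3-methylbut-3-en-1-yl 4-methoxybenzoate | COc1ccc(C(=O)O[C@@H](CC(C)=C)[C@H]2[C@](O)(C(C)C)CC[C@]2(C)CC=C)cc1
F3 | step 7 | (1R,4R,5S,6S)-4-hydroxydauc-8-en-6-yl 4-methoxybenzoate | COc1ccc(C(=O)O[C@H]2CC(C)=CC[C@@]3(C)CC[C@@](O)(C(C)C)[C@H]23)cc1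
F4 | step 3 | analogue of 7 with prop-1-en-2-yl in place of propan-2-yl on C4 (same configuration) | CC1(C[C@H](O)[C@H]2[C@](O)(C(C)=C)CC[C@]2(C)B3OC(C)(C)C(C)(C)O3)OCCO1
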